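The target is cut at both bonds of the diaryl ketone carbon, the one atom that links C1′ of the 2‑hydroxy‑4,6‑dimethoxyphenyl ring (ring A) to C5 of the benzo ring of the 2,2‑dimethyl‑2H‑chromene; this carbon is delivered as carbon monoxide. A single palladium‑catalysed carbonylative Suzuki–Miyaura coupling joins a di‑ortho‑oxygenated ring A iodide, CO and a chromen‑5‑yl pinacol boronate, forming both aryl–carbonyl bonds without closing a ring. Both partners carry their phenol as a MOM ether; the boronate is made from phloroglucinol through a chroman‑4‑one whose carbonyl tells the 5‑OH from the 7‑OH. One acidic step then frees both phenols.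

Key step: step 9

Remark on the chemistry: the target has no stereocentre and no stereogenic double bond, so it is achiral and no enantiocontrol is needed. The only stereocentre on the route, C4 of carbinol 10 and mesylate 11, is racemic and is erased in step 7.

**Ring A iodide**

Step 1
Reactants: 1 3,5-dimethoxyphenol
Product: 2 1,3-dimethoxy-5-(methoxymethoxy)benzene
Conditions: NaH, MOMCl, DMF, 0 °C → rt
Reagents that add atoms: chloromethyl methyl ether (MOMCl), COCCl
Why: Williamson-type O-alkylation of the sodium phenoxide by the reactive α-chloro ether should give the MOM ether, which also serves as the directing group for step 2.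

Step 2
Reactants: 2 1,3-dimethoxy-5-(methoxymethoxy)benzene
Product: 4 2-iodo-3,5-dimethoxy-1-(methoxymethoxy)benzene, via [2,4-dimethoxy-6-(methoxymethoxy)phenyl]lithium 3 (not isolated)
Conditions: n-BuLi, TMEDA, THF, 0 °C; then I2, −78 °C → rt
Reagents that add atoms: iodine, II
Why: Directed ortho-metalation: the MOM acetal chelates lithium better than a methyl ether, so deprotonation should occur at the C–H flanked by OMOM and OMe (two equivalent sites) instead of the one between the two OMe groups, and iodinolysis of the aryllithium fixes iodine there.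

**Chromenyl boronate**

Step 3
Reactants: 5 phloroglucinol; 6 3-methylbut-2-enoic acid
Product: 7 5,7-dihydroxy-2,2-dimethylchroman-4-one
Conditions: P2O5/MeSO3H, 70 °C
Reagents that add atoms: none
Why: Friedel–Crafts acylation of the C3-symmetric triol followed by intramolecular oxa-Michael closure of the ortho phenol onto the enone should give one chromanone, since symmetry removes any regiochemical choice and the new aryl ketone deactivates the ring towards a second annulation.

Step 4
Reactants: 7 5,7-dihydroxy-2,2-dimethylchroman-4-one
Product: 8 5-hydroxy-7-(methoxymethoxy)-2,2-dimethylchroman-4-one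
Conditions: MOMCl (1.05 equiv), K2CO3, acetone, 0 °C → rt
Reagents that add atoms: chloromethyl methyl ether (MOMCl), COCCl
Why: Selective O-alkylation: the 5-OH is held in a hydrogen bond to the C4 carbonyl and is poorly nucleophilic, whereas the 7-OH (para to the carbonyl, more acidic) is alkylated under mild carbonate conditions.

Step 5
Reactants: 8 5-hydroxy-7-(methoxymethoxy)-2,2-dimethylchroman-4-one
Product: 9 7-(methoxymethoxy)-2,2-dimethyl-4-oxochroman-5-yl trifluoromethanesulfonate
Conditions: Tf2O, pyridine, CH2Cl2, 0 °C
Reagents that add atoms: trifluoromethanesulfonic anhydride, O=S(=O)(OS(=O)(=O)C(F)(F)F)C(F)(F)F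
Why: O-sulfonylation of the one remaining phenol by the strongly electrophilic anhydride overcomes the chelation, and the pyridine buffer keeps the MOM acetal intact.

Step 6
Reactants: 9 7-(methoxymethoxy)-2,2-dimethyl-4-oxochroman-5-yl trifluoromethanesulfonate
Product: 10 rac-4-hydroxy-7-(methoxymethoxy)-2,2-dimethylchroman-5-yl trifluoromethanesulfonate
Conditions: NaBH4, MeOH/THF, 0 °C
Reagents that add atoms: none
Why: Borohydride reduction of the aryl ketone leaves aryl triflate and MOM ether untouched at 0 °C; the C4 stereocentre is formed racemic on purpose because the next step removes it.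

Step 7
Reactants: 10 rac-4-hydroxy-7-(methoxymethoxy)-2,2-dimethylchroman-5-yl trifluoromethanesulfonate
Product: 12 7-(methoxymethoxy)-2,2-dimethyl-2H-chromen-5-yl trifluoromethanesulfonate, via rac-4-(methylsulfonyloxy)-7-(methoxymethoxy)-2,2-dimethylchroman-5-yl trifluoromethanesulfonate 11 (not isolated)
Conditions: Ms2O, Et3N, CH2Cl2, 0 °C → rt; then DBU, rt
Reagents that add atoms: none
Why: Sulfonylation–elimination: the benzylic mesylate, activated by the ring oxygen (ortho) and the C7 oxygen (para), should eliminate readily under amine base, only C3 carries β-hydrogens so only the C3=C4 alkene can form, and the non-acidic medium spares the MOM group.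

Step 8
Reactants: 12 7-(methoxymethoxy)-2,2-dimethyl-2H-chromen-5-yl trifluoromethanesulfonate
Product: 13 2-[7-(methoxymethoxy)-2,2-dimethyl-2H-chromen-5-yl]-4,4,5,5-tetramethyl-1,3,2-dioxaborolane
Conditions: B2pin2, PdCl2(dppf) (5 mol%), KOAc, 1,4-dioxane, 85 °C
Reagents that add atoms: bis(pinacolato)diboron, CC1(C)OB(OC1(C)C)B1OC(C)(C)C(C)(C)O1
Why: Miyaura borylation: oxidative addition of the aryl triflate, acetate-assisted transmetalation with the diboron and reductive elimination should give the boronate, and acetate is too weak a base to trigger Suzuki homocoupling.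

**Coupling and deprotection**

Step 9
Reactants: 4 2-iodo-3,5-dimethoxy-1-(methoxymethoxy)benzene; 13 2-[7-(methoxymethoxy)-2,2-dimethyl-2H-chromen-5-yl]-4,4,5,5-tetramethyl-1,3,2-dioxaborolane
Product: 14 [2,4-dimethoxy-6-(methoxymethoxy)phenyl][7-(methoxymethoxy)-2,2-dimethyl-2H-chromen-5-yl]methanone
Conditions: CO (1 atm), PEPPSI-IPr (5 mol%), Cs2CO3, PhCl (trace H2O), 80 °C, slow addition of 13
Reagents that add atoms: carbon monoxide, [C-]#[O+]
Why: Pd(0)–NHC inserts into the C–I bond of 4, CO coordinates and migratory insertion gives an aroyl–Pd(II) species, the carbonate-activated boronate 13 transfers its chromen-5-yl group, and reductive elimination releases ketone 14, so both bonds to the carbonyl carbon form in one catalytic cycle. The closest known reaction type is the carbonylative Suzuki–Miyaura coupling of 2,6-disubstituted aryl iodides with arylboron reagents under bulky NHC–palladium catalysis. No ring is closed and no stereocentre is created. The selectivity required is carbonylative over direct biaryl coupling: the OMOM and OMe groups flanking the aryl–Pd bond hinder transmetalation at that stage, while CO insertion into this electron-rich aryl–Pd bond is fast and moves the metal one atom away from the congestion; the CO atmosphere and slow addition of 13 should reinforce this. Both phenols are masked as MOM ethers so that no phenoxide can trap the aroyl–palladium intermediate as an ester, and the chromene alkene and the aryl ethers are inert under these conditions.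

Step 10
Reactants: 14 [2,4-dimethoxy-6-(methoxymethoxy)phenyl][7-(methoxymethoxy)-2,2-dimethyl-2H-chromen-5-yl]methanone
Product: 15 (2-hydroxy-4,6-dimethoxyphenyl)(7-hydroxy-2,2-dimethyl-2H-chromen-5-yl)methanone
Conditions: conc. HCl (cat.), MeOH, 40 °C
Reagents that add atoms: none
Why: Acid-catalysed acetal exchange with methanol should cleave both MOM ethers (the one ortho to the ketone especially easily), while the aryl methyl ethers and the 2,2-dimethylchromene, whose alkene is deactivated by the 5-aroyl group, should survive these mild conditions.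

**Compound list**

1 | 3,5-dimethoxyphenol | COc1cc(O)cc(OC)c1 | starting material
2 | 1,3-dimethoxy-5-(methoxymethoxy)benzene | COCOc1cc(OC)cc(OC)c1 | intermediate
3 | [2,4-dimethoxy-6-(methoxymethoxy)phenyl]lithium | [Li]c1c(OC)cc(OC)cc1OCOC | intermediate
4 | 2-iodo-3,5-dimethoxy-1-(methoxymethoxy)benzene | COCOc1cc(OC)cc(OC)c1I | intermediate
5 | phloroglucinol (benzene-1,3,5-triol) | Oc1cc(O)cc(O)c1 | starting material
6 | 3-methylbut-2-enoic acid | CC(C)=CC(=O)O | starting material
7 | 5,7-dihydroxy-2,2-dimethylchroman-4-one | CC1(C)CC(=O)c2c(O)cc(O)cc2O1 | intermediate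
8 | 5-hydroxy-7-(methoxymethoxy)-2,2-dimethylchroman-4-one | COCOc1cc(O)c2C(=O)CC(C)(C)Oc2c1 | intermediate
9 | 7-(methoxymethoxy)-2,2-dimethyl-4-oxochroman-5-yl trifluoromethanesulfonate | COCOc1cc(OS(=O)(=O)C(F)(F)F)c2C(=O)CC(C)(C)Oc2c1 | intermediate
10 | rac-4-hydroxy-7-(methoxymethoxy)-2,2-dimethylchroman-5-yl trifluoromethanesulfonate (racemic at C4) | COCOc1cc(OS(=O)(=O)C(F)(F)F)c2C(O)CC(C)(C)Oc2c1 | intermediate
11 | rac-4-(methylsulfonyloxy)-7-(methoxymethoxy)-2,2-dimethylchroman-5-yl trifluoromethanesulfonate (racemic at C4) | COCOc1cc(OS(=O)(=O)C(F)(F)F)c2C(OS(C)(=O)=O)CC(C)(C)Oc2c1 | intermediate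
12 | 7-(methoxymethoxy)-2,2-dimethyl-2H-chromen-5-yl trifluoromethanesulfonate | COCOc1cc(OS(=O)(=O)C(F)(F)F)c2C=CC(C)(C)Oc2c1 | intermediate
13 | 2-[7-(methoxymethoxy)-2,2-dimethyl-2H-chromen-5-yl]-4,4,5,5-tetramethyl-1,3,2-dioxaborolane | COCOc1cc(B2OC(C)(C)C(C)(C)O2)c2C=CC(C)(C)Oc2c1 | intermediate
14 | [2,4-dimethoxy-6-(methoxymethoxy)phenyl][7-(methoxymethoxy)-2,2-dimethyl-2H-chromen-5-yl]methanone | COCOc1cc(C(=O)c2c(OCOC)cc(OC)cc2OC)c2C=CC(C)(C)Oc2c1 | intermediate
15 | (2-hydroxy-4,6-dimethoxyphenyl)(7-hydroxy-2,2-dimethyl-2H-chromen-5-yl)methanone | COc1cc(O)c(C(=O)c2cc(O)cc3c2C=CC(C)(C)O3)c(OC)c1 | target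

Total step count: 10. Longest linear sequence: 8 steps (steps 3–10, from phloroglucinol).

**Steps most likely to fail**

Step 9. Transmetalation may outrun CO insertion and give the direct biaryl. The hindered boronate may also protodeboronate, or the aroyl–palladium species may be intercepted by water. The fallback forms the two aryl–carbonyl bonds in separate operations and sets out from triflate 12. Palladium-catalysed aminocarbonylation (Pd(OAc)2, Xantphos, CO 1 atm, MeNHOMe·HCl, K3PO4, toluene, 90 °C) should give N-methoxy-N-methyl-7-(methoxymethoxy)-2,2-dimethyl-2H-chromene-5-carboxamide F1. Iodide 4 is converted by iodine–lithium exchange (n-BuLi, THF, −78 °C) into aryllithium 3, which adds to F1. Collapse of the chelated tetrahedral adduct on work-up returns to the route at ketone 14.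

Step 2. Lithiation may occur partly at the C–H between the two methoxy groups, giving the regioisomeric iodide. The fallback uses the stronger carbamate directing group and sets out from phenol 1. Carbamoylation (ClCONEt2, K2CO3, MeCN, reflux) should give 3,5-dimethoxyphenyl N,N-diethylcarbamate F2. Lithiation ortho to the carbamate (s-BuLi, TMEDA, THF, −78 °C) with an iodine quench at that temperature should give 2-iodo-3,5-dimethoxyphenyl N,N-diethylcarbamate F3. Hydrolysis (NaOH, EtOH/H2O, reflux) then gives 2-iodo-3,5-dimethoxyphenol F4, and MOM protection (NaH, MOMCl, DMF) returns to the route at iodide 4.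

Step 7. Elimination may stall, or ionisation of the mesylate may lead to substitution or loss of the MOM group. The preceding reduction also exposes the peri triflate to an alkoxide. The fallback moves reduction and dehydration ahead of triflation and sets out from chromanone 8. NaBH4 reduction (MeOH/THF, 0 °C → rt) should give rac-7-(methoxymethoxy)-2,2-dimethylchromane-4,5-diol F5. The free peri phenol lets water leave through an ortho-quinone methide on gentle warming (cat. PPTS, toluene, 60 °C), which tautomerises to 7-(methoxymethoxy)-2,2-dimethyl-2H-chromen-5-ol F6. Triflation (Tf2O, pyridine, CH2Cl2, 0 °C) returns to the route at triflate 12.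

Further compounds
F1 | step 9 | N-methoxy-N-methyl-7-(methoxymethoxy)-2,2-dimethyl-2H-chromene-5-carboxamide | CON(C)C(=O)c1cc(OCOC)cc2OC(C)(C)C=Cc12
F2 | step 2 | 3,5-dimethoxyphenyl N,N-diethylcarbamate | CCN(CC)C(=O)Oc1cc(OC)cc(OC)c1
F3 | step 2 | 2-iodo-3,5-dimethoxyphenyl N,N-diethylcarbamate | CCN(CC)C(=O)Oc1cc(OC)cc(OC)c1I
F4 | step 2 | 2-iodo-3,5-dimethoxyphenol | COc1cc(O)c(I)c(OC)c1
F5 | step 7 | rac-7-(methoxymethoxy)-2,2-dimethylchromane-4,5-diol | COCOc1cc(O)c2C(O)CC(C)(C)Oc2c1
F6 | step 7 | 7-(methoxymethoxy)-2,2-dimethyl-2H-chromen-5-ol | COCOc1cc(O)c2C=CC(C)(C)Oc2c1
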